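X stands at 47.2% of the charge at the top of the green run, from 0.025 M of E, but at 28.4% at the top of the grey run, from 0.10 M, so the larger charge holds the smaller share.

| flask | E | remark | time |
|---|---|---|---|
| green | 0.025 M | run made earlier |  |
| grey | 0.10 M | run made earlier |  |
| flask | 0.050 M |  | 5.0 d |

| green: time / d | green: X / % | grey: time / d | grey: X / % |
|---|---|---|---|
| 0.0417 | 38.6 | 0.0417 | 28.1 |
| 0.0833 | 45.3 | 0.0833 | 28.4 |
| 0.167 | 47.2 | 0.167 | 27.4 |
| 0.417 | 43.0 | 0.417 | 25.8 |
| 0.833 | 39.5 | 0.833 | 24.3 |
| 1.67 | 33.3 | 1.67 | 20.8 |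
| 4.00 | 25.4 | 4.00 | 15.6 |

(readings scatter by 0.5 percentage points)

- steps under discussion: E <-> X + Z; X <-> G

1. time up to 5.0 d at which X stands highest
2. the amount of X, in percent of the E charged, at that time

E ⇌ X + Z makes one Z for each X, so I take each peak as a quasi-equilibrium and count G as nil there. With x the fraction of the charge standing as X, I define the peak constant as the charge times x squared, divided by the fraction left as E. The green peak reads 0.0105 M and the grey peak 0.0113 M. I replace them by their mean, 0.0109 M, which gives the flask x = 37.1%. But the two readings alone give 36.6% and 37.5%, so the mean shifts x by 0.47 percentage points, less than the scatter of a reading. The grey run reads 28.1% at 0.0417 d and 27.4% at 0.167 d, either side of its top, so I expect a broad, flat peak in the flask too, with its top between 0.0833 d and 0.167 d, the times of the two peaks.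

The forecast gives 36.8% (35.8% to 37.8%) at 0.095 d (0.07 d to 0.13 d), a figure that differs from mine: “Balancing relaxation against this drift puts the peak near 0.09 d”.

The flask gives 37.3% at 0.0949 d, when G holds 1.36% of the charge and E 61.3%.

    E ⇌ X + Z (K = 0.0120 M, k = 1.70 × 10⁻⁴ s⁻¹)
    X ⇌ G (K = 2.10, k = 5.60 × 10⁻⁶ s⁻¹)

This peak gives a peak constant of 0.0111 M. Carried to a further flask, charged with 0.020 M of E, the constant 0.0109 M gives x = 51.4%, and that flask peaks at 50.8%.

(The numbers in the tables are calculated on assumed constants.)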